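The slowness of this flask can be reckoned by hand, and the reckoning starts with how much catalyst stays at work.

    starting material + free catalyst ⇌ catalyst intermediate (K1 = 4.46 L mol⁻¹, k1 = 8.80 L mol⁻¹ min⁻¹)
    catalyst intermediate → free catalyst + product (k2 = 4.27 min⁻¹)
    crystals ⇌ product, rate k3*(cs3 - [product]) while solid is left; crystals form when [product] > cs3 (cs3 = 23 mM, k3 = 1.75 min⁻¹)
    free catalyst + impurity → spent catalyst (k4 = 676 L mol⁻¹ min⁻¹)
    2 catalyst intermediate ⇌ resting dimer, settled at all times (K5 = 680 L mol⁻¹)

starting material 0.25 M; free catalyst 1.2 mol%; impurity 2.6 mM; time 40 min

- in percentages every species weighs as the starting material in it: one resting dimer counts as two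
- for product the crystals are counted in
- a doubled species enters its step squared and goes two at a time
- as a solid, counted per litre of solution: crystals
- run time (flask): 40 min

1. how much product and crystals together there is at 40 min, in percent of the starting material charged
2. the change that raises the amount of product and crystals together at 40 min, in percent of the starting material charged most ("none" if none brings more than 2 percentage points) (violet / amber / red / none)
3. amount of product and crystals together at 40 min, in percent of the starting material charged, after violet

- violet: doubling the amount of free catalyst, all else as stated
- amber: doubling the dissolution coefficient of step 3, all else as stated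
- red: doubling the solubility in step 3, all else as stated

Each impurity takes one catalyst for good, so a charge of 3.00 mM less 2.6 mM of impurity leaves 0.400 mM, the surviving catalyst. One objection is that starting material competes for free catalyst. But binding returns catalyst through the intermediate, and with the survivors taken as free catalyst the impurity decays with a time of 3.70 min, shorter than the run.

The value 1.1 for K1 times c(starting material) suggests step one stands at balance. Yet the intermediate falls back at 1.97 min⁻¹, slower than it goes forward at 4.27 min⁻¹, so a steady state is the better estimate: c(catalyst intermediate)/c(free catalyst) = 0.352. With this ratio frozen at its starting value, starting material decays pseudo-first-order with 0.00178 min⁻¹, and the converted fraction, one minus exp(−κt), is 6.87 % at 40 min.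

That ignores the extra catalyst working while impurity lasts. Integrating the impurity's decay gives a burst of 2.23 mM times the logarithm of charge over survivors, 4.48 mM. The reckoning for the flask is therefore 8.67 %. The resting dimer would hold 3.69 % of the survivors, which is small.

The catalytic rates contain neither product nor crystals, so amber and red leave the total unchanged. Violet leaves 3.40 mM of survivors and 0.0151 min⁻¹, which gives 45.9 %. The dimer term there reaches 31.4 %, so this figure should stand high. The choice is violet.

The forecast gives 8.3 %, violet and 42 %, below this reckoning in both flasks. Its ground for the choice: “Crystals only move material between dissolved and solid product, and nothing feeds back from product”.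

The simulation gives 8.31 %, violet with a gain of 34 percentage points, and 42.1 %.

In the flask, half of the poisoning turnover is done by 0.657 min and half of the binding turnover by 14.8 min. At 40.0 min in the flask, the reckoned 0.400 mM of surviving catalyst is to be set beside free catalyst at 9.77 %, catalyst intermediate at 3.16 % and resting dimer at 0.407 % of the catalyst charged, while spent catalyst holds 86.7 %. In the neighbour flask with 3 mol% of free catalyst, the survivors come to 4.90 mM, and the same reckoning gives 58.6 %. That neighbour flask computes to 54.0 %.

All constants come from no measurement; the flask was simulated.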